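## The problem

6-Hydroxyluteolin 6,7-disulfate (17) is a flavone in which benzo ring A is fused to the 4-pyranone ring C and the catechol ring B is attached at C2. It has no stereocentre; the only sp3 stereocentre met on the way, the carbinol carbon of 7, is racemic and is erased by oxidation, so no stereocontrol is needed. The difficulty lies in the five phenolic oxygens: O6 and O7 must carry sulfate monoesters while O5, O3' and O4' stay free. O5 is hydrogen-bonded to the C4 carbonyl and so protects itself against amine–SO3 reagents, but the ring B catechol does not, so the pairs O6/O7 and O3'/O4' must be told apart before sulfation. The aryl sulfate monoesters are cleaved by strong protic or Lewis acids, and the 5,6,7-trihydroxy ring A that precedes them is a pyrogallol-type system that oxidises in air under base; every operation from the unmasking of ring A onward must therefore be mild. The 5,6,7-oxygen pattern is best taken from a symmetric 3,4,5-trioxygenated benzene, whose derived phenol has two equivalent ortho positions. The feature that makes the key step possible is ring B: its oxygens sit on the adjacent carbons C3' and C4', each flanked by an unsubstituted CH (C2' and C5'), so that C2'–C3'–C4'–C5' maps onto a symmetric 2,3-dioxygenated buta-1,3-diene and C1'–C6' onto a terminal alkyne on C2 of the chromone.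

## Retrosynthesis

**Sulfate and silyl cuts (17 ⇒ 16 ⇒ 15).** The two Si–O bonds at O3' and O4' are cut first, then the two S–O bonds at O6 and O7. Silyl removal is placed after sulfation because fluoride is a deprotection that an aryl sulfate monoester tolerates; the reverse order would expose the ring B catechol to the sulfating agent. Precursor 15 has O5, O6 and O7 free and carries no charge, so it is far easier to handle than 16. The forward sulfation must stop at O6 and O7, which the hydrogen bond from O5–H to the C4 carbonyl should ensure.

**Benzyl cuts (15 ⇒ 14).** Three O–CH2Ph bonds on ring A are cut. Benzyl is preferred to methyl, whose removal needs boron or aluminium halides that would also strip the silyl ethers. Hydrogenolysis is orthogonal to the ring B silyl ethers, and the benzyl groups arrive with the commercial starting material 1. The forward reaction must leave the pyranone C2=C3 bond unreduced.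

**Ring B (14 ⇒ 10 + 12, through 13).** After formal return of two hydrogens to C2' and C5' (the cyclohexa-1,4-diene 13), the bonds C1'–C2' and C5'–C6' are cut. The neighbouring cuts are C2–C1' (cross-coupling at a 2-functionalised chromone) and the pyranone bonds (routes that bring in ring B as a preformed, separately protected catechol). Against these, the chosen cut creates the catechol oxygens directly as silyl ethers, already distinguished from the benzyl-protected ring A, and the symmetric diene leaves no regiochemical question. Precursor 10 lacks ring B altogether and diene 12 is a one-step derivative of 11. The forward reaction must add at the terminal alkyne in preference to C2=C3 and then dehydrogenate cleanly.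

**Diene (12 ⇒ 11).** Two O–Si bonds are cut, leading to commercial butane-2,3-dione 11. The forward reaction is a double enol silylation.

**Alkyne unmasking and ring C (10 ⇒ 9 ⇒ 8).** The C–Si bond of the alkyne is cut, then the O1–C2 bond of the pyranone, which opens ring C to the o-hydroxyaryl diynone 8. Closure by conjugate addition of the phenol to an ynone is preferred to the classical dehydrative closure of a 1,3-dicarbonyl chain for two reasons. An alkynyl 1,3-dicarbonyl chain can also close through its enol oxygen onto the alkyne and give an isomeric 4-pyranone. That route also needs an ortho-acetylation of 3, which would call for Lewis-acid acylation and endanger the benzyl ethers. The forward reaction must close in the 6-endo mode; the silyl cap keeps nucleophiles from the remote alkyne carbon.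

**Diynone (8 ⇒ 7 ⇒ 4 + 5, through 6).** The ketone is taken back to carbinol 7, and the bond between the carbinol carbon (future C4) and the alkyne carbon (future C3) is cut. The commercial diyne 5, through its mono-lithio derivative 6, supplies C3, C2, C1' and C6' in one piece. The precursor is the simple salicylaldehyde 4. The forward reaction must add an acetylide to an aldehyde deactivated by an ortho phenoxide.

**Ring A aldehyde (4 ⇒ 3 ⇒ 1, through 2).** The C4a–C4 bond is cut (ortho-formylation of phenol 3), and the phenol oxygen is traced to the formyl group of 1 by an oxidative aryl migration through formate 2. The two ortho positions of 3 are equivalent, so the formylation is regiochemically unambiguous. Magnesium-mediated formylation is chosen over Friedel–Crafts chemistry for the sake of the benzyl ethers. Compound 1 is commercial.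

## Roads not taken

Alternative 1: The cut is C4a–C5 of ring A, which unravels into a polyketide-like side chain on a preformed 2-aryl-4-pyranone, namely rac-methyl 4-{6-[3,4-bis(benzyloxy)phenyl]-4-oxo-4H-pyran-2-yl}-2-(methoxymethoxy)-3-oxobutanoate A2. In the forward key step, base would convert A2 into a dienolate whose ring carbon (the future C4a) attacks the ester carbonyl. Enolisation would then give 3',4'-bis(benzyloxy)-5,7-dihydroxy-6-(methoxymethoxy)flavone A1.
- Merits: the closure is biomimetic. Ring B is a robust benzyl-protected arene from the start, and no cycloaddition at a weakly activated alkyne is needed. After sulfation the ring B benzyl ethers of A1 could be removed by hydrogenolysis, which aryl sulfates tolerate, so the end game is at least as clean as that of the chosen plan.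
- Weak points: A2 must itself be assembled by several C-acylations on a pyranone. It has three acidic sites, and the weakly nucleophilic pyranone carbon competes with O-acylation and with retro-Claisen loss of the α-alkoxy ester. The differentiation that A1 delivers (O6 alone) is not the one the target needs, since O6 and O7 must be sulfated alike and O5 looks after itself.
- Comparison: the chosen plan buys ring A with all three oxygens in place and reaches 10 by well-tried reactions. It carries one demanding step, whereas the road through A2 carries an uncertain ring closure and a long precursor synthesis.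

Alternative 2: The cut is the acyl–arene bond C4–C4a of ring C. Phenol 3, the same intermediate as in the chosen plan, would be added to ethyl 3-[3,4-bis(triisopropylsilyloxy)phenyl]prop-2-ynoate A5, and the ester hydrolysed to (Z)-3-[3,4-bis(triisopropylsilyloxy)phenyl]-3-[3,4,5-tris(benzyloxy)phenoxy]prop-2-enoic acid A4. Mixed-anhydride activation of A4 and intramolecular Friedel–Crafts acylation at the ortho carbon of the aryloxy ring would close ring C to 5,6,7-tris(benzyloxy)-3',4'-bis(triisopropylsilyloxy)flavone A3.
- Merits: about three steps lead from 3 to A3, against six from 3 to 14, although A5 has to be prepared on a side branch. The symmetry of the phenol again leaves one ortho position, ring B arrives complete with silyl ethers orthogonal to benzyl, and intramolecular acylation of an electron-rich arene is a more proven reaction type than a Diels–Alder addition to a vinylogous ynone. On step count and on the precedent for the key step this road is the better one.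
- Weak points: the closure of A4 liberates a strong carboxylic acid and passes through acylium-like species. The ring being acylated carries three benzyl ethers, one of which ends peri to the new carbonyl and is the most prone to acidolysis. The silyl ethers must survive both this acid and the basic ester hydrolysis. Only the Z isomer of A4 can close; phenol additions to alkynoates such as A5 give geometric mixtures that equilibrate under acid, and basic hydrolysis can expel the phenoxide by retro-oxa-Michael reaction.
- Comparison: the chosen plan sets against this that every ring-forming step runs under neutral or weakly basic conditions that benzyl and silyl ethers tolerate, and that no alkene geometry has to be held. Alkyne 10 could also take other dienes if ring B analogues were wanted.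

Alternative 3: Three bonds of ring C are cut at once (C4a–C4, C4–C3 and O1–C2). In the forward key step 2-iodo-3,4,5-tris(methoxymethoxy)phenol A7, a carbonyl carbon introduced by carbonylation, and 4-ethynyl-1,2-bis(benzyloxy)benzene A8 would combine under PdCl2(PPh3)2 and an amine base. The product would be 3',4'-bis(benzyloxy)-5,6,7-tris(methoxymethoxy)flavone A6.
- Merits: this is the most convergent road. Both aromatic rings arrive complete in A7 and A8, and the acetal and benzyl groups of A6 are orthogonal. The end game from A6 (acid removal of the acetals, sulfation, hydrogenolysis) needs no fluoride step. If the carbonylation works on A7, this road is shorter and more economical than the chosen plan.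
- Weak points: in A7 the iodine sits between a hydroxyl and an acetal-protected oxygen on a very electron-rich ring. Oxidative addition should be slow and protodeiodination competitive. When carbonyl insertion lags, direct coupling of A7 with A8 followed by closure to a benzofuran skeleton takes over, and 5-exo closure after carbonylation (the aurone skeleton) is a further leak. A7 itself needs an oxidative phenol synthesis and an iodination. The final hydrogenolysis must spare C2=C3 in a polar, sulfated substrate.
- Comparison: the chosen plan uses no pressurised toxic gas and no metal-catalysed step at a doubly ortho-substituted arene. Its differentiation of ring B from ring A comes from the way ring B is built, not from separately protected building blocks such as A7 and A8.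

Key step: step 8

Remark on the chemistry: the target is taken in the free bis(hydrogen sulfate) form as drawn. The sulfate salt 16 is written with its pyridinium counter-ions, and the final work-up includes a cold acidification that gives the drawn acid form.

## Route

Step 1
Reactants: 1 3,4,5-tris(benzyloxy)benzaldehyde
Product: 3 3,4,5-tris(benzyloxy)phenol, via aryl formate 2 (not isolated)
Conditions: mCPBA, CH2Cl2, 0 °C → rt; then K2CO3 (cat.), MeOH, rt
Reagents that add atoms: 3-chloroperbenzoic acid (mCPBA), O=C(OO)c1cccc(Cl)c1
Why: Baeyer–Villiger (Dakin-type) oxidation: in the Criegee adduct the electron-rich aryl group with its para alkoxy donor migrates in preference to hydride, giving formate 2, which is methanolysed under mild base; benzyl ethers are inert to both stages.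

Step 2
Reactants: 3 3,4,5-tris(benzyloxy)phenol
Product: 4 2,3,4-tris(benzyloxy)-6-hydroxybenzaldehyde
Conditions: MgCl2, Et3N, (CH2O)n, MeCN, reflux; aq HCl work-up
Reagents that add atoms: paraformaldehyde (formaldehyde), C=O
Why: Magnesium-mediated ortho-formylation (Casnati–Skattebøl): the magnesium phenoxide delivers formaldehyde to the ortho carbon through a chelate, and a second formaldehyde oxidises the benzylic alkoxide by Oppenauer-type hydride transfer. The two ortho positions of 3 are equivalent, so one aldehyde can form, and no Lewis acid able to cleave benzyl ethers is present.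

Step 3
Reactants: 4 2,3,4-tris(benzyloxy)-6-hydroxybenzaldehyde, 5 1,4-bis(trimethylsilyl)buta-1,3-diyne
Product: 7 rac-1-[2,3,4-tris(benzyloxy)-6-hydroxyphenyl]-5-(trimethylsilyl)penta-2,4-diyn-1-ol, via lithium silylbutadiynide 6 (not isolated)
Conditions: 5 (2.6 equiv), MeLi·LiBr (2.5 equiv), THF, −78 °C → rt; then 4, −78 → 0 °C; aq NH4Cl
Reagents that add atoms: none
Why: 1,2-Addition of a lithium acetylide to an aldehyde: MeLi·LiBr removes one silyl group of 5 to give 6, the first equivalent of 6 deprotonates the phenol and the second adds to the carbonyl. The carbinol stereocentre forms as a racemate and is erased in step 4.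

Step 4
Reactants: 7 rac-1-[2,3,4-tris(benzyloxy)-6-hydroxyphenyl]-5-(trimethylsilyl)penta-2,4-diyn-1-ol
Product: 8 1-[2,3,4-tris(benzyloxy)-6-hydroxyphenyl]-5-(trimethylsilyl)penta-2,4-diyn-1-one
Conditions: MnO2 (activated, excess), CH2Cl2, rt
Reagents that add atoms: none
Why: MnO2 oxidation of a benzylic and propargylic secondary alcohol to the ynone under neutral heterogeneous conditions; the free phenol, the benzyl ethers and the C-silyl group are untouched.

Step 5
Reactants: 8 1-[2,3,4-tris(benzyloxy)-6-hydroxyphenyl]-5-(trimethylsilyl)penta-2,4-diyn-1-one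
Product: 9 5,6,7-tris(benzyloxy)-2-[(trimethylsilyl)ethynyl]-4H-chromen-4-one
Conditions: 4-(dimethylamino)pyridine (DMAP, 0.2 equiv), DMF, 0 °C → rt
Reagents that add atoms: none
Why: Amine-catalysed 6-endo-dig oxa-Michael cyclisation of an o-alkynoylphenol: DMAP adds reversibly to the β-carbon and the phenol displaces it by addition–elimination at the same carbon, which directs closure to the chromone and away from the 5-exo (aurone-type) mode. The silyl cap shields the remote alkyne carbon.

Step 6
Reactants: 9 5,6,7-tris(benzyloxy)-2-[(trimethylsilyl)ethynyl]-4H-chromen-4-one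
Product: 10 5,6,7-tris(benzyloxy)-2-ethynyl-4H-chromen-4-one
Conditions: Bu4NF, AcOH, THF, −20 → 0 °C
Reagents that add atoms: none
Why: Fluoride-induced protodesilylation of an alkynylsilane, fast because the departing acetylide is stabilised by conjugation to the chromone; AcOH protonates the acetylide at once and keeps basic fluoride from adding to the electron-poor enyne or opening the pyranone.

Step 7
Reactants: 11 butane-2,3-dione
Product: 12 2,3-bis(tert-butyldimethylsilyloxy)buta-1,3-diene
Conditions: TBSOTf (2.2 equiv), Et3N (3 equiv), CH2Cl2, 0 °C → rt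
Reagents that add atoms: tert-butyldimethylsilyl trifluoromethanesulfonate (TBSOTf), CC(C)(C)[Si](C)(C)OS(=O)(=O)C(F)(F)F
Why: Double soft enolisation and O-silylation of a 1,2-diketone with a silyl triflate and a tertiary amine, the standard access to 2,3-bis(silyloxy)buta-1,3-dienes; the tert-butyldimethylsilyl group is chosen so that the ring B oxygens later survive hydrogenolysis and sulfation.

Step 8
Reactants: 10 5,6,7-tris(benzyloxy)-2-ethynyl-4H-chromen-4-one, 12 2,3-bis(tert-butyldimethylsilyloxy)buta-1,3-diene
Product: 14 5,6,7-tris(benzyloxy)-3',4'-bis(tert-butyldimethylsilyloxy)flavone, via cyclohexa-1,4-diene adduct 13 (not isolated)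
Conditions: 12 (3 equiv), 2,6-di-tert-butyl-4-methylphenol (BHT, cat.), toluene, 130 °C, sealed tube; excess 12 removed in vacuo; then 2,3-dichloro-5,6-dicyano-1,4-benzoquinone (DDQ, 1.2 equiv), CH2Cl2, 0 °C → rt
Reagents that add atoms: none
Why: Thermal Diels–Alder reaction of normal electron demand followed by quinone dehydrogenation; the closest known reaction type is the cycloaddition of 2,3-bis(silyloxy)buta-1,3-dienes to acetylenic esters and ketones with subsequent aromatisation to protected catechols. The HOMO of the s-cis conformer of 12, raised by two silyloxy donors, combines with the LUMO of the terminal alkyne of 10, which is lowered by conjugation through C2=C3 to the C4 carbonyl, and C1'–C2' and C5'–C6' form in one concerted, suprafacial event. Ring B thus closes as a six-membered carbocycle by intermolecular [4+2] cycloaddition, first as the cyclohexa-1,4-diene 13. DDQ then abstracts hydride from a doubly allylic CH2 of 13 (the cation is stabilised by a silyloxy group) and loss of a proton from the other CH2 gives the arene, so the ring B oxygens appear as the silyl ethers of 14. No stereocentre is formed at any stage. The selectivity required is addition at the alkyne and not at C2=C3: the terminal alkyne is sterically open, whereas C2=C3 is trisubstituted, carries the O1 donor and belongs to the partly aromatic pyranone, and the symmetric diene excludes regioisomers. No Lewis acid is used, because complexation of the C4 carbonyl would make C2 the most electrophilic site and invite stepwise Mukaiyama–Michael attack by the silyl enol ether. Benzyl ethers are inert to DDQ at room temperature, and BHT restrains radical oligomerisation of the alkyne.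

Step 9
Reactants: 14 5,6,7-tris(benzyloxy)-3',4'-bis(tert-butyldimethylsilyloxy)flavone
Product: 15 3',4'-bis(tert-butyldimethylsilyloxy)-5,6,7-trihydroxyflavone
Conditions: H2 (1 atm), Pd/C (10%), EtOAc–THF, rt
Reagents that add atoms: none
Why: Hydrogenolysis of aryl benzyl ethers over palladium on carbon; aryl silyl ethers, the pyranone C2=C3 bond and the carbonyl are inert under one atmosphere of hydrogen in a non-protic solvent, so ring A alone is unmasked.

Step 10
Reactants: 15 3',4'-bis(tert-butyldimethylsilyloxy)-5,6,7-trihydroxyflavone
Product: 16 bis(pyridinium) 3',4'-bis(tert-butyldimethylsilyloxy)-5-hydroxyflavone-6,7-diyl bis(sulfate)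
Conditions: SO3·pyridine (8 equiv), pyridine, 45 °C, argon
Reagents that add atoms: sulfur trioxide–pyridine complex, [O-]S(=O)(=O)[n+]1ccccc1
Why: O-Sulfation of phenols with an amine–SO3 complex: O7 and O6 react, whereas O5 is tied in a hydrogen bond to the C4 carbonyl and is the least nucleophilic hydroxyl of a flavone. The ring B oxygens are blocked as silyl ethers, which tolerate pyridine.

Step 11
Reactants: 16 bis(pyridinium) 3',4'-bis(tert-butyldimethylsilyloxy)-5-hydroxyflavone-6,7-diyl bis(sulfate)
Product: 17 6-hydroxyluteolin 6,7-disulfate
Conditions: KF, MeOH, rt; then aq HCl to pH 2, 0 °C; C18 desalting, freeze-drying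
Reagents that add atoms: none
Why: Fluoride cleavage of aryl silyl ethers (strong Si–F bond, phenoxide leaving group) under conditions to which aryl sulfate monoesters are stable; brief cold acidification converts the salt into the bis(hydrogen sulfate) drawn for 17.

## Compound list

1 | 3,4,5-tris(benzyloxy)benzaldehyde | O=Cc1cc(OCc2ccccc2)c(OCc2ccccc2)c(OCc2ccccc2)c1 | starting material
2 | 3,4,5-tris(benzyloxy)phenyl formate | O=COc1cc(OCc2ccccc2)c(OCc2ccccc2)c(OCc2ccccc2)c1 | intermediate
3 | 3,4,5-tris(benzyloxy)phenol | Oc1cc(OCc2ccccc2)c(OCc2ccccc2)c(OCc2ccccc2)c1 | intermediate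
4 | 2,3,4-tris(benzyloxy)-6-hydroxybenzaldehyde | O=Cc1c(O)cc(OCc2ccccc2)c(OCc2ccccc2)c1OCc1ccccc1 | intermediate
5 | 1,4-bis(trimethylsilyl)buta-1,3-diyne | C[Si](C)(C)C#CC#C[Si](C)(C)C | starting material
6 | lithium 4-(trimethylsilyl)buta-1,3-diyn-1-ide | [Li+].[C-]#CC#C[Si](C)(C)C | intermediate
7 | rac-1-[2,3,4-tris(benzyloxy)-6-hydroxyphenyl]-5-(trimethylsilyl)penta-2,4-diyn-1-ol | OC(C#CC#C[Si](C)(C)C)c1c(O)cc(OCc2ccccc2)c(OCc2ccccc2)c1OCc1ccccc1 | intermediate
8 | 1-[2,3,4-tris(benzyloxy)-6-hydroxyphenyl]-5-(trimethylsilyl)penta-2,4-diyn-1-one | O=C(C#CC#C[Si](C)(C)C)c1c(O)cc(OCc2ccccc2)c(OCc2ccccc2)c1OCc1ccccc1 | intermediate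
9 | 5,6,7-tris(benzyloxy)-2-[(trimethylsilyl)ethynyl]-4H-chromen-4-one | C[Si](C)(C)C#Cc1cc(=O)c2c(OCc3ccccc3)c(OCc3ccccc3)c(OCc3ccccc3)cc2o1 | intermediate
10 | 5,6,7-tris(benzyloxy)-2-ethynyl-4H-chromen-4-one | C#Cc1cc(=O)c2c(OCc3ccccc3)c(OCc3ccccc3)c(OCc3ccccc3)cc2o1 | intermediate
11 | butane-2,3-dione | CC(=O)C(C)=O | starting material
12 | 2,3-bis(tert-butyldimethylsilyloxy)buta-1,3-diene | C=C(O[Si](C)(C)C(C)(C)C)C(=C)O[Si](C)(C)C(C)(C)C | intermediate
13 | 5,6,7-tris(benzyloxy)-2-[4,5-bis(tert-butyldimethylsilyloxy)cyclohexa-1,4-dien-1-yl]-4H-chromen-4-one | O=c1cc(C2=CCC(O[Si](C)(C)C(C)(C)C)=C(O[Si](C)(C)C(C)(C)C)C2)oc2cc(OCc3ccccc3)c(OCc3ccccc3)c(OCc3ccccc3)c12 | intermediate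
14 | 5,6,7-tris(benzyloxy)-3',4'-bis(tert-butyldimethylsilyloxy)flavone | O=c1cc(-c2ccc(O[Si](C)(C)C(C)(C)C)c(O[Si](C)(C)C(C)(C)C)c2)oc2cc(OCc3ccccc3)c(OCc3ccccc3)c(OCc3ccccc3)c12 | intermediate
15 | 3',4'-bis(tert-butyldimethylsilyloxy)-5,6,7-trihydroxyflavone | O=c1cc(-c2ccc(O[Si](C)(C)C(C)(C)C)c(O[Si](C)(C)C(C)(C)C)c2)oc2cc(O)c(O)c(O)c12 | intermediate
16 | bis(pyridinium) 3',4'-bis(tert-butyldimethylsilyloxy)-5-hydroxyflavone-6,7-diyl bis(sulfate) | O=c1cc(-c2ccc(O[Si](C)(C)C(C)(C)C)c(O[Si](C)(C)C(C)(C)C)c2)oc2cc(OS(=O)(=O)[O-])c(OS(=O)(=O)[O-])c(O)c12.c1cc[nH+]cc1.c1cc[nH+]cc1 | intermediate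
17 | 6-hydroxyluteolin 6,7-disulfate [2-(3,4-dihydroxyphenyl)-5-hydroxy-4-oxo-4H-chromene-6,7-diyl bis(hydrogen sulfate)] | O=c1cc(-c2ccc(O)c(O)c2)oc2cc(OS(=O)(=O)O)c(OS(=O)(=O)O)c(O)c12 | target

## Step count and least certain steps

Total: 11 steps. Longest linear sequence: 10 steps (steps 1–6 and 8–11, from 1); step 7 is a one-step branch.

**Step 8 (key step).** The cycloaddition may be too slow. The alkyne is activated only vinylogously, and the bulky 2,3-disubstituted diene populates its s-cis conformer poorly. At the temperature then required, the terminal alkyne may oligomerise or the diene may decompose. During dehydrogenation, loss of a silyl group in place of a proton from the oxocarbenium intermediate would partly unmask ring B.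
Fallback: ring B is brought in as a preformed arylalkyne, setting out from 4 and rejoining the route at 14. Commercial 3,4-dihydroxybenzaldehyde would be bis-silylated (TBSCl, imidazole) to 3,4-bis(tert-butyldimethylsilyloxy)benzaldehyde F1. Aprotic Colvin homologation (Me3SiCHN2, LiN(i-Pr)2, THF) would give 4-ethynyl-1,2-bis(tert-butyldimethylsilyloxy)benzene F2. F2 would be lithiated with n-BuLi and added in excess to 4 to give the propargylic alcohol rac-1-[2,3,4-tris(benzyloxy)-6-hydroxyphenyl]-3-[3,4-bis(tert-butyldimethylsilyloxy)phenyl]prop-2-yn-1-ol F3. MnO2 oxidation would give the ynone 1-[2,3,4-tris(benzyloxy)-6-hydroxyphenyl]-3-[3,4-bis(tert-butyldimethylsilyloxy)phenyl]prop-2-yn-1-one F4, and cyclisation with catalytic DMAP as in step 5 would give 14.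

**Step 3.** Addition to the aldehyde may be incomplete, because the ortho phenoxide and three alkoxy donors deactivate it. The very electron-rich o-hydroxybenzylic, propargylic carbinol may also ionise towards an o-quinone methide during work-up.
Fallback: the phenol is masked first, setting out from 4 and rejoining at 8. Treatment of 4 with MOMCl and i-Pr2NEt would give 2,3,4-tris(benzyloxy)-6-(methoxymethoxy)benzaldehyde F5. Addition of 6 (now only a slight excess) would give rac-1-[2,3,4-tris(benzyloxy)-6-(methoxymethoxy)phenyl]-5-(trimethylsilyl)penta-2,4-diyn-1-ol F6. MnO2 oxidation would give 1-[2,3,4-tris(benzyloxy)-6-(methoxymethoxy)phenyl]-5-(trimethylsilyl)penta-2,4-diyn-1-one F7. Mild acid (HCl in MeOH–THF, 0 °C) would remove the acetal, which is activated by the ortho carbonyl, and give 8.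

**Step 5.** Closure may go in the 5-exo mode at the α-carbon. The catalyst may add at the remote alkyne, or the C-silyl group may be lost early and the exposed diyne decompose.
Fallback: an enaminone relay, setting out from 8 and rejoining at 9. Diethylamine in THF at 0 °C would add to the β-carbon to give 3-(diethylamino)-1-[2,3,4-tris(benzyloxy)-6-hydroxyphenyl]-5-(trimethylsilyl)pent-2-en-4-yn-1-one F8. Warming F8 in toluene with a little AcOH would close the ring by addition–elimination at that carbon, releasing the amine and giving 9 with the 6-endo connectivity fixed.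

**Step 10.** Sulfation may be incomplete at the hindered O6, which is flanked by O5–H and the newly sulfated O7. Forcing conditions may sulfate O5 as well, and the triol may oxidise before it is consumed. The lipophilic–ionic salt may be hard to purify.
Fallback: neutral sulfate diesters, setting out from 15 and rejoining at 17. 2,2,2-Trichloroethyl chlorosulfate with Et3N and DMAP in THF would give 3',4'-bis(tert-butyldimethylsilyloxy)-5-hydroxyflavone-6,7-diyl bis(2,2,2-trichloroethyl) bis(sulfate) F9, which can be purified on silica and resubmitted if under-sulfated. HF·pyridine in THF would remove the silyl ethers to give 2-(3,4-dihydroxyphenyl)-5-hydroxy-4-oxo-4H-chromene-6,7-diyl bis(2,2,2-trichloroethyl) bis(sulfate) F10. Zn and HCO2NH4 in MeOH would cleave the trichloroethyl groups reductively, and cold acidification as in step 11 would give 17.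

## Further compounds

F1 | step 8 | 3,4-bis(tert-butyldimethylsilyloxy)benzaldehyde | O=Cc1ccc(O[Si](C)(C)C(C)(C)C)c(O[Si](C)(C)C(C)(C)C)c1
F2 | step 8 | 4-ethynyl-1,2-bis(tert-butyldimethylsilyloxy)benzene | C#Cc1ccc(O[Si](C)(C)C(C)(C)C)c(O[Si](C)(C)C(C)(C)C)c1
F3 | step 8 | rac-1-[2,3,4-tris(benzyloxy)-6-hydroxyphenyl]-3-[3,4-bis(tert-butyldimethylsilyloxy)phenyl]prop-2-yn-1-ol | OC(C#Cc1ccc(O[Si](C)(C)C(C)(C)C)c(O[Si](C)(C)C(C)(C)C)c1)c1c(O)cc(OCc2ccccc2)c(OCc2ccccc2)c1OCc1ccccc1
F4 | step 8 | 1-[2,3,4-tris(benzyloxy)-6-hydroxyphenyl]-3-[3,4-bis(tert-butyldimethylsilyloxy)phenyl]prop-2-yn-1-one | O=C(C#Cc1ccc(O[Si](C)(C)C(C)(C)C)c(O[Si](C)(C)C(C)(C)C)c1)c1c(O)cc(OCc2ccccc2)c(OCc2ccccc2)c1OCc1ccccc1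
F5 | step 3 | 2,3,4-tris(benzyloxy)-6-(methoxymethoxy)benzaldehyde | COCOc1cc(OCc2ccccc2)c(OCc2ccccc2)c(OCc2ccccc2)c1C=O
F6 | step 3 | rac-1-[2,3,4-tris(benzyloxy)-6-(methoxymethoxy)phenyl]-5-(trimethylsilyl)penta-2,4-diyn-1-ol | COCOc1cc(OCc2ccccc2)c(OCc2ccccc2)c(OCc2ccccc2)c1C(O)C#CC#C[Si](C)(C)C
F7 | step 3 | 1-[2,3,4-tris(benzyloxy)-6-(methoxymethoxy)phenyl]-5-(trimethylsilyl)penta-2,4-diyn-1-one | COCOc1cc(OCc2ccccc2)c(OCc2ccccc2)c(OCc2ccccc2)c1C(=O)C#CC#C[Si](C)(C)C
F8 | step 5 | 3-(diethylamino)-1-[2,3,4-tris(benzyloxy)-6-hydroxyphenyl]-5-(trimethylsilyl)pent-2-en-4-yn-1-one (alkene geometry not fixed) | CCN(CC)C(C#C[Si](C)(C)C)=CC(=O)c1c(O)cc(OCc2ccccc2)c(OCc2ccccc2)c1OCc1ccccc1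
F9 | step 10 | 3',4'-bis(tert-butyldimethylsilyloxy)-5-hydroxyflavone-6,7-diyl bis(2,2,2-trichloroethyl) bis(sulfate) | O=c1cc(-c2ccc(O[Si](C)(C)C(C)(C)C)c(O[Si](C)(C)C(C)(C)C)c2)oc2cc(OS(=O)(=O)OCC(Cl)(Cl)Cl)c(OS(=O)(=O)OCC(Cl)(Cl)Cl)c(O)c12
F10 | step 10 | 2-(3,4-dihydroxyphenyl)-5-hydroxy-4-oxo-4H-chromene-6,7-diyl bis(2,2,2-trichloroethyl) bis(sulfate) | O=c1cc(-c2ccc(O)c(O)c2)oc2cc(OS(=O)(=O)OCC(Cl)(Cl)Cl)c(OS(=O)(=O)OCC(Cl)(Cl)Cl)c(O)c12
A1 | alternative 1 | 3',4'-bis(benzyloxy)-5,7-dihydroxy-6-(methoxymethoxy)flavone | O=c1cc(-c2ccc(OCc3ccccc3)c(OCc3ccccc3)c2)oc2cc(O)c(OCOC)c(O)c12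
A2 | alternative 1 | rac-methyl 4-{6-[3,4-bis(benzyloxy)phenyl]-4-oxo-4H-pyran-2-yl}-2-(methoxymethoxy)-3-oxobutanoate | COCOC(C(=O)OC)C(=O)Cc1cc(=O)cc(-c2ccc(OCc3ccccc3)c(OCc3ccccc3)c2)o1
A3 | alternative 2 | 5,6,7-tris(benzyloxy)-3',4'-bis(triisopropylsilyloxy)flavone | O=c1cc(-c2ccc(O[Si](C(C)C)(C(C)C)C(C)C)c(O[Si](C(C)C)(C(C)C)C(C)C)c2)oc2cc(OCc3ccccc3)c(OCc3ccccc3)c(OCc3ccccc3)c12
A4 | alternative 2 | (Z)-3-[3,4-bis(triisopropylsilyloxy)phenyl]-3-[3,4,5-tris(benzyloxy)phenoxy]prop-2-enoic acid | OC(=O)/C=C(\Oc1cc(OCc2ccccc2)c(OCc2ccccc2)c(OCc2ccccc2)c1)c1ccc(O[Si](C(C)C)(C(C)C)C(C)C)c(O[Si](C(C)C)(C(C)C)C(C)C)c1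
A5 | alternative 2 | ethyl 3-[3,4-bis(triisopropylsilyloxy)phenyl]prop-2-ynoate | CCOC(=O)C#Cc1ccc(O[Si](C(C)C)(C(C)C)C(C)C)c(O[Si](C(C)C)(C(C)C)C(C)C)c1
A6 | alternative 3 | 3',4'-bis(benzyloxy)-5,6,7-tris(methoxymethoxy)flavone | O=c1cc(-c2ccc(OCc3ccccc3)c(OCc3ccccc3)c2)oc2cc(OCOC)c(OCOC)c(OCOC)c12
A7 | alternative 3 | 2-iodo-3,4,5-tris(methoxymethoxy)phenol | COCOc1cc(O)c(I)c(OCOC)c1OCOC
A8 | alternative 3 | 4-ethynyl-1,2-bis(benzyloxy)benzene | C#Cc1ccc(OCc2ccccc2)c(OCc2ccccc2)c1
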